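**Retrosynthetic overview**
1. The 2H-pyran ring (O1–C2–C3=C4–C4a=C8a) is made last, from its five-membered isomer. This is a 2,3-dihydrofuran (O–C3–C4–C4a–C8a) that carries the finished tertiary carbinol C2–OH outside the ring. Alkoxide-driven one-atom ring expansion and loss of the freed C3 oxygen give O1–C8a and C3=C4 in one flask.
2. Enabling feature: C8a is the alkoxy-bearing sp2 carbon of a vinylogous ester (O–C8a=C4a–C5=O) in the dearomatised ring, so it swaps alkoxy groups like an acyl carbon. The two oxygens sit on the vicinal carbons C2 and C3, so the swap runs through a five-membered 1,3-dioxolane-type adduct and never breaks the C2–O bond. C2 is quaternary, so elimination can only give C3=C4.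
3. The dihydrofuran comes from 5-exo opening of a (2R,3R)-epoxide linked to C4a through CH2. That epoxide comes from reductive Knoevenagel coupling (C4–C4a bond) of the acylfilicinic acid with 2,3-epoxygeranial.
4. Acylfilicinic acid: Friedel–Crafts acylation of phloroglucinol with (R)-2-methylbutanoyl chloride, then dearomative gem-dimethylation. Epoxygeranial: Sharpless epoxidation of geraniol (sets C2), then oxidation.
5. Ring order: carbocycle (arene, then dearomatised) → dihydrofuran → 2H-pyran.

Key step: step 7

Assumption: (R)-2-methylbutanoic acid is taken as a purchasable enantiopure acid, and all triketone tautomers are drawn in the enol form used in the target SMILES.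

**Step 1**
Reactants: 1 (R)-2-methylbutanoic acid
Product: 2 (R)-2-methylbutanoyl chloride
Conditions: (COCl)2 (1.2 equiv), DMF (cat.), CH2Cl2, 0 °C → rt
Reagents that add atoms: oxalyl chloride O=C(Cl)C(=O)Cl
Why: Vilsmeier-type activation converts the acid into its chloride under cold, non-enolising conditions, so the α-stereocentre should be carried over unchanged.

**Step 2**
Reactants: 2 (R)-2-methylbutanoyl chloride; 3 phloroglucinol
Product: 4 (2R)-2-methyl-1-(2,4,6-trihydroxyphenyl)butan-1-one
Conditions: AlCl3 (4 equiv), PhNO2/CH2Cl2, 0 → 40 °C; aq HCl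
Reagents that add atoms: none
Why: Friedel–Crafts C-acylation of the threefold symmetric, very electron-rich arene can give only one monoketone, the chelated aryl ketone slows a second acylation, and the side-chain stereocentre takes no part.

**Step 3**
Reactants: 4 (2R)-2-methyl-1-(2,4,6-trihydroxyphenyl)butan-1-one
Product: 5 (R)-2-methylbutanoylfilicinic acid
Conditions: MeI (2.2 equiv), NaOMe (3 equiv), MeOH, 0 °C → rt; acidify
Reagents that add atoms: iodomethane CI
Why: In this dearomative double C-methylation of the acylphloroglucinol anion, the first methyl raises the nucleophilicity of its own ring carbon, so the second should enter there and lock the ring as the 6,6-dimethylcyclohexadienone, while the triketonate charge protects the side-chain α-CH from deprotonation.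

**Step 4**
Reactants: 6 geraniol
Product: 7 (2R,3R)-2,3-epoxygeraniol
Conditions: Ti(Oi-Pr)4 (5 mol %), D-(−)-DIPT (7 mol %), t-BuOOH, 4 Å MS, CH2Cl2, −20 °C
Reagents that add atoms: tert-butyl hydroperoxide CC(C)(C)OO
Why: In the Sharpless asymmetric epoxidation the titanium–tartrate complex binds the allylic hydroxyl, so only the 2,3-alkene reacts, and D-(−)-tartrate controls the face to give the (2R,3R)-epoxide, which fixes the tertiary C–O stereocentre of the target.

**Step 5**
Reactants: 7 (2R,3R)-2,3-epoxygeraniol
Product: 8 (2S,3R)-2,3-epoxygeranial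
Conditions: TEMPO (10 mol %), PhI(OAc)2 (1.1 equiv), CH2Cl2, 0 °C → rt
Reagents that add atoms: none
Why: Oxoammonium oxidation stops at the aldehyde and leaves the epoxide and the trisubstituted alkene untouched; the descriptor at C2 changes only because of CIP ranking.

**Step 6**
Reactants: 5 (R)-2-methylbutanoylfilicinic acid; 8 (2S,3R)-2,3-epoxygeranial
Product: 11 dihydrofuran carbinol (five-membered-ring isomer of the hydrated target), via alkylidene trione 9 (not isolated), via C-alkylated epoxide 10 (not isolated)
Conditions: Hantzsch ester (1.1 equiv), L-proline (20 mol %), CH2Cl2, 0 °C → rt; then K2CO3 (2.5 equiv), MeOH, 0 °C → rt; pH 5 work-up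
Reagents that add atoms: none
Why: Three-component reductive alkylation (Knoevenagel condensation at the only free ring CH, then conjugate hydride transfer from the Hantzsch ester) forms the C–CH2 bond without O-alkylation, the trans-epoxide forbids an intramolecular hetero-Diels–Alder escape of 9, and under carbonate the enolate oxygen next to CMe2 (the closure that leaves the fully chelated triketonate) opens the epoxide 5-exo-tet at its secondary carbon with inversion, which sets the (S) ring carbon and leaves the tertiary C–O bond intact.

**Step 7**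
Reactants: 11 dihydrofuran carbinol
Product: 14 target CNP0313486.1, via ring-expanded 3-chromanol 12 (not isolated), via 3-mesylate 13 (not isolated)
Conditions: KHMDS (2.2 equiv), THF, −20 °C → rt; MsCl (1.1 equiv), −78 → −20 °C; KOt-Bu (1.5 equiv), −20 → 0 °C; pH 6 buffer; exclusion of light
Reagents that add atoms: methanesulfonyl chloride CS(=O)(=O)Cl (its CH3SO2 group is present only in 13 and leaves again)
Why: Proposed new method: KHMDS forms the dianion of 11, whose tertiary alkoxide adds to the enol-ether carbon C8a of the vinylogous ester to give a 2,7-dioxabicyclo[2.2.1]heptane ketal enolate, and this collapses by expelling the secondary alkoxide on C3, so that the five-membered ring O–C3–C4–C4a–C8a is exchanged for the six-membered ring O1–C2–C3–C4–C4a–C8a of 12; low-temperature mesylation of the freed alkoxide (13) and anti E2 elimination with KOt-Bu then install C3=C4. The closest known reaction types are the base-induced O-to-O acyl migration in 1,2-diol monoesters through a cyclic orthoester anion and the alkali-induced isomerisation of 2-(1-hydroxy-1-methylethyl)dihydrofuro-fused quinolones into 3-hydroxy-2,2-dimethyldihydropyrano isomers, neither of which has been run on the enol ether of a cyclic β-triketone or coupled to an elimination. The ring-closing attack is 6-endo-trig with respect to the new pyran and at the same time 5-exo-trig with respect to the transient dioxolane, both favourable. No new stereocentre is formed: no bond to C2 is broken at any stage, so the (R) centre from the epoxidation is carried over with retention, and the C3 centre is erased. The step needs (i) attack at sp2 C8a to beat 3-exo-tet return to the epoxide, which acyl-type transfer through a five-membered adduct should do and which would in any case only regenerate 11, (ii) the equilibrium to favour 12, secured by the less basic secondary alkoxide and the less strained six-membered vinylogous ester and drained by the irreversible elimination, (iii) MsCl to choose the alkoxide over the far less basic triketonate, and (iv) elimination towards C4 only, secured by the quaternary C2. Basic, cold and dark conditions avoid ionisation of the allylic C2–O1 bond and retro-oxa-6π opening, the two channels that could racemise 14.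

**Compound list**
1 | (R)-2-methylbutanoic acid | CC[C@@H](C)C(=O)O | starting material
2 | (R)-2-methylbutanoyl chloride | CC[C@@H](C)C(=O)Cl | intermediate
3 | phloroglucinol (benzene-1,3,5-triol) | Oc1cc(O)cc(O)c1 | starting material
4 | (2R)-2-methyl-1-(2,4,6-trihydroxyphenyl)butan-1-one | CC[C@@H](C)C(=O)c1c(O)cc(O)cc1O | intermediate
5 | 3,5-dihydroxy-6,6-dimethyl-2-[(2R)-2-methylbutanoyl]cyclohexa-2,4-dien-1-one | CC[C@@H](C)C(=O)C1=C(O)C=C(O)C(C)(C)C1=O | intermediate
6 | geraniol | CC(C)=CCC/C(C)=C/CO | starting material
7 | [(2R,3R)-3-methyl-3-(4-methylpent-3-en-1-yl)oxiran-2-yl]methanol | OC[C@H]1O[C@]1(C)CCC=C(C)C | intermediate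
8 | (2S,3R)-3-methyl-3-(4-methylpent-3-en-1-yl)oxirane-2-carbaldehyde | O=C[C@H]1O[C@]1(C)CCC=C(C)C | intermediate
9 | 5-hydroxy-2,2-dimethyl-4-{[(2R,3R)-3-methyl-3-(4-methylpent-3-en-1-yl)oxiran-2-yl]methylidene}-6-[(2R)-2-methylbutanoyl]cyclohex-5-ene-1,3-dione (exocyclic alkene geometry not defined) | CC[C@@H](C)C(=O)C1=C(O)C(=C[C@H]2O[C@]2(C)CCC=C(C)C)C(=O)C(C)(C)C1=O | intermediate (not isolated)
10 | 3,5-dihydroxy-6,6-dimethyl-4-{[(2R,3R)-3-methyl-3-(4-methylpent-3-en-1-yl)oxiran-2-yl]methyl}-2-[(2R)-2-methylbutanoyl]cyclohexa-2,4-dien-1-one | CC[C@@H](C)C(=O)C1=C(O)C(C[C@H]2O[C@]2(C)CCC=C(C)C)=C(O)C(C)(C)C1=O | intermediate (not isolated)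
11 | (2S)-4-hydroxy-2-[(2R)-2-hydroxy-6-methylhept-5-en-2-yl]-7,7-dimethyl-5-[(2R)-2-methylbutanoyl]-2,3-dihydro-1-benzofuran-6(7H)-one | CC[C@@H](C)C(=O)C1=C(O)C2=C(O[C@@H](C2)[C@](C)(O)CCC=C(C)C)C(C)(C)C1=O | intermediate
12 | (2R,3S)-3,5-dihydroxy-2,8,8-trimethyl-2-(4-methylpent-3-en-1-yl)-6-[(2R)-2-methylbutanoyl]-3,4-dihydro-2H-chromen-7(8H)-one | CC[C@@H](C)C(=O)C1=C(O)C2=C(O[C@](C)(CCC=C(C)C)[C@@H](O)C2)C(C)(C)C1=O | intermediate (not isolated)
13 | 3-O-methanesulfonate of 12, (2R,3S) | CC[C@@H](C)C(=O)C1=C(O)C2=C(O[C@](C)(CCC=C(C)C)[C@@H](OS(C)(=O)=O)C2)C(C)(C)C1=O | intermediate (not isolated)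
14 | (2R)-5-hydroxy-2,8,8-trimethyl-2-(4-methylpent-3-en-1-yl)-6-[(2R)-2-methylbutanoyl]-2H-chromen-7(8H)-one | CC[C@@H](C)C(=O)C1=C(O)C2=C(O[C@](C)(CCC=C(C)C)C=C2)C(C)(C)C1=O | target

Total step count: 7
Longest linear sequence: 5 steps (1, 2, 3, 6, 7)

**Steps most likely to fail**

**Step 7.**
- What may go wrong: the alkoxide exchange may stall on the dihydrofuran side. It may also leak through epoxide re-formation and re-closure by the other enol oxygen, after which sulfonylation would hit the wrong oxygen.
- The fallback uses only known chemistry. It sets out from 6 and 5 and comes back at 12.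
- Geraniol 6 is epoxidised with L-(+)-DIPT to (2S,3S)-2,3-epoxygeraniol F1, which is oxidised with TEMPO/PhI(OAc)2 to (2R,3S)-2,3-epoxygeranial F2.
- F2 is joined to 5 by the same Hantzsch-ester reductive alkylation, through the alkylidene trione F3, to give the C-alkylated (2S,3S)-epoxide F4.
- Acid (CSA or BF3·OEt2, CH2Cl2, −78 °C) then opens the epoxide 6-endo-tet at its tertiary carbon with inversion. This is the acid-mode cyclisation known for epoxyprenyl phenols and enols.
- Inverting the enantiomeric epoxide leads to the same (2R,3S)-alcohol 12, which is now isolated. Mesylation of its triketonate salt and base elimination, as in the second half of step 7, lead to 14.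

**Step 6.**
- What may go wrong: the acidic enol may open the epoxide at its tertiary carbon during the coupling, which would invert C2 and erode the stereochemical purity. The amine catalyst may attack the epoxy aldehyde, or a second molecule of 5 may add to the alkylidene.
- The fallback keeps the medium basic throughout. It sets out from 7 and comes back at 11.
- Appel iodination (I2, PPh3, imidazole) gives (2S,3R)-2-(iodomethyl)-3-methyl-3-(4-methylpent-3-en-1-yl)oxirane F5.
- The dipotassium salt of 5 is C-alkylated with F5 in aqueous methanol, a protic medium that favours carbon over oxygen. This gives 10, which closes 5-exo in the same basic solution to 11.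

**Step 3.**
- What may go wrong: methylation may spread over both free ring carbons and the oxygens, or run on to tri- and tetramethyl compounds.
- The fallback blocks one ring carbon first. It sets out from 4 and comes back at 11.
- Reductive alkylation of 4 with 8 and Hantzsch ester, through the o-quinone methide F6, gives the aromatic C-alkylated epoxide F7.
- K2CO3/MeOH closes F7 5-exo through the hydroxyl para to the acyl group, giving the aromatic dihydrobenzofuran carbinol F8.
- Only one ring CH is then left, so MeI/NaOMe can place both methyl groups only there, and this dearomatises F8 directly to 11.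

**Further compounds**
F1 | step 7 | [(2S,3S)-3-methyl-3-(4-methylpent-3-en-1-yl)oxiran-2-yl]methanol | OC[C@@H]1O[C@@]1(C)CCC=C(C)C
F2 | step 7 | (2R,3S)-3-methyl-3-(4-methylpent-3-en-1-yl)oxirane-2-carbaldehyde | O=C[C@@H]1O[C@@]1(C)CCC=C(C)C
F3 | step 7 | (2S,3S)-epoxide diastereomer of alkylidene trione 9 | CC[C@@H](C)C(=O)C1=C(O)C(=C[C@@H]2O[C@@]2(C)CCC=C(C)C)C(=O)C(C)(C)C1=O
F4 | step 7 | (2S,3S)-epoxide diastereomer of C-alkylated epoxide 10 | CC[C@@H](C)C(=O)C1=C(O)C(C[C@@H]2O[C@@]2(C)CCC=C(C)C)=C(O)C(C)(C)C1=O
F5 | step 6 | (2S,3R)-2-(iodomethyl)-3-methyl-3-(4-methylpent-3-en-1-yl)oxirane | IC[C@H]1O[C@]1(C)CCC=C(C)C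
F6 | step 3 | o-quinone methide from 4 and 8 (exocyclic alkene geometry not defined) | CC[C@@H](C)C(=O)C1=C(O)C(=C[C@H]2O[C@]2(C)CCC=C(C)C)C(=O)C=C1O
F7 | step 3 | (2R)-2-methyl-1-(2,4,6-trihydroxy-3-{[(2R,3R)-3-methyl-3-(4-methylpent-3-en-1-yl)oxiran-2-yl]methyl}phenyl)butan-1-one | CC[C@@H](C)C(=O)c1c(O)cc(O)c(C[C@H]2O[C@]2(C)CCC=C(C)C)c1O
F8 | step 3 | (2R)-1-{(2S)-4,6-dihydroxy-2-[(2R)-2-hydroxy-6-methylhept-5-en-2-yl]-2,3-dihydro-1-benzofuran-5-yl}-2-methylbutan-1-one | CC[C@@H](C)C(=O)c1c(O)cc2O[C@@H](Cc2c1O)[C@](C)(O)CCC=C(C)C
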